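Raising the temperature from 20 °C to 60 °C multiplies the unfolding of free enzyme by 1.4 × 10⁶ but its catalysis by 1.8.

    starting material + free enzyme → product + free enzyme, rate k1*[starting material]*[free enzyme]/(1 + ([starting material]/Km1) + ([product]/Kp1)) (Km1 = 0.26 M, Kp1 = 1.2 mM, k1 = 1.7 × 10⁵ /M/s, Ea1 = 12.0 kJ/mol)
    starting material ⇌ dormant form (K2 = 23, k2 = 5.7 × 10⁻⁴ /s, Ea2 = 92.0 kJ/mol, ΔH2 = −57.0 kJ/mol)
    free enzyme → unfolded enzyme (k3 = 4.4 × 10⁻⁵ /s, Ea3 = 288 kJ/mol)
    (constants at 20 °C)

| flask | starting material | free enzyme | temperature | time |
|---|---|---|---|---|
| south-west | 0.10 M | 8.1 µM | 60 °C | 10 min |
| south | 0.10 M | 8.1 µM | 20 °C | 10 min |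
| north | 0.10 M | 8.1 µM | 40 °C | 10 min |

- the constants hold at 20 °C; other temperatures follow from the activation energies and enthalpies

1. the flask with the highest amount of product, in percent of the starting material charged ("all alike" if they lie within 1.5 percentage points) (south-west / south / north / all alike)
2. final product, as a percentage of the starting material charged, in south-west
3. final product, as a percentage of the starting material charged, in south
4. final product, as a percentage of the starting material charged, in north

Follow one molecule of free enzyme: at each instant it either turns over or unfolds. Let k be the rate constant of the catalytic step, u that of unfolding, c the charge of starting material, S and P the concentrations of starting material and product. With Km and Kp the constants of the rate law, a small step of product dP then uses up an amount k·[free enzyme]·dt equal to (1 + S/Km + P/Kp)·dP/S. Summed from zero, with S = c − P, the bill for product P is (1 + c/Kp)·ln(c/(c − P)) + P·(1/Km − 1/Kp).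

In south-west the free enzyme has a mean lifetime of 15.7 ms, and k·[free enzyme]/u comes to 0.0390. This number is the enzyme budget, the sum of k·[free enzyme]·dt over the time the enzyme lasts, and in south-west product stops where the bill equals it.

In the first instants of south-west the denominator stands at 1.38 and each enzyme turns over 22200 /s. Within the lifetime the drain to dormant form, at 0.0530 /s, takes hardly any of the starting material. In the middle of south-west, product reaches Kp, 1.2 mM, where the inhibition term P/Kp equals 1, against 1.38 for the rest of the denominator. With S close to c the bill in south-west is quadratic in P, and it meets the budget of 0.0390 at 1.82 mM, or 1.82 % of the charge.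

In south hardly any of the free enzyme unfolds during the run, since u·t is 0.0264, and the budget is 815. The bill for 99.0 % of the charge is 306, so south can pay. Starting material in south also turns dormant while it waits for the enzyme, and summing that drain along the run, with the denominator at its mean, takes about 1.77 % of the charge. This reckoning therefore gives 98.2 % for south. It offers no figure for north, which lies between the other two in temperature, so it sets south above south-west and leaves north open.

The forecast also ranks south first, with 98.2 % there, 53 % in north and 1.8 % in south-west, reasoning that “the warm flasks stop early, especially with strong product inhibition”.

The simulation gives 1.81 % in south-west, 98.3 % in south and 54.1 % in north, so south stands highest, as forecast. The bill for south-west's 1.81 % comes to 0.0386, against its budget of 0.0390. The neighbouring flask, south with 0.40 M of starting material, has the budget of south, 815. That exceeds the bill of 536 for 91.9 % of product, but falls short of the bill of 951 for 97.8 % of product, the part of the charge no longer standing as starting material. At 10.0 min that flask holds 91.9 % product, 5.87 % dormant form and 2.2 % starting material.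

Its constants were set for the occasion.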